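(Readings and results stem from a simulated flask with made-up constants; the scatter is artificial.)

In green the dose entered at 0.200 /min of the charge, while product rose at 0.193 /min between 3.00 min and 4.00 min; these were so close that I integrated nothing for your quick number. Your hunch, more enzyme and more product, held in the earlier runs: at 4.00 min green stood above teal and teal above violet.

| flask | starting material | enzyme | remark | time |
|---|---|---|---|---|
| violet | 0.050 M (fed, over 5.0 min) | 0.0093 mol% | run made earlier; the fed solution adds 0.20 times the starting volume |  |
| teal | 0.050 M (fed, over 5.0 min) | 0.051 mol% | run made earlier; the fed solution adds 0.20 times the starting volume |  |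
| green | 0.050 M (fed, over 5.0 min) | 0.19 mol% | run made earlier; the fed solution adds 0.20 times the starting volume |  |
| north | 0.050 M (fed, over 5.0 min) | 0.08 mol% | the fed solution adds 0.20 times the starting volume | 5.0 min |
| east | 0.050 M (fed, over 5.0 min) | 0.1 mol% | the fed solution adds 0.20 times the starting volume | 5.0 min |
| north-west | 0.050 M (fed, over 5.0 min) | 0.05 mol% | the fed solution adds 0.20 times the starting volume | 5.0 min |
| south-west | 0.050 M (fed, over 5.0 min) | 0.2 mol% | the fed solution adds 0.20 times the starting volume | 5.0 min |
| south-east | 0.050 M (fed, over 5.0 min) | 0.015 mol% | the fed solution adds 0.20 times the starting volume | 5.0 min |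
| north-east | 0.050 M (fed, over 5.0 min) | 0.012 mol% | the fed solution adds 0.20 times the starting volume | 5.0 min |

| run | time / min | product / % | starting material / % |
|---|---|---|---|
| violet | 0.667 | 0 | 13.6 |
| violet | 1.33 | 2.5 | 25.1 |
| violet | 2.00 | 3.3 | 36.9 |
| violet | 3.00 | 6.4 | 54.7 |
| violet | 4.00 | 10.9 | 69.1 |
| teal | 0.333 | 1.1 | 5.7 |
| teal | 0.833 | 5.1 | 12.9 |
| teal | 1.50 | 11.4 | 20.4 |
| teal | 2.50 | 20.7 | 29.8 |
| teal | 4.00 | 41.8 | 36.9 |
| green | 0.667 | 5.7 | 5.5 |
| green | 1.33 | 18.9 | 9.6 |
| green | 2.00 | 29.8 | 8.9 |
| green | 3.00 | 50.2 | 10.4 |
| green | 4.00 | 69.5 | 11.2 |

(readings scatter by 1 percentage point)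

- charges are per starting volume, the dose included; the dosed solution carries all of it
- the numbers in the tables scatter by 1 percentage point (one standard deviation)
- reactions considered so far: starting material + enzyme -> product + enzyme; enzyme <-> dormant form; enzyme + product -> spent catalyst
- percentages count the whole charge, also what has not yet gone in

- ranking by amount of product, in percent of the starting material charged, from high to low, at 5.0 min (north / east / north-west / south-west / south-east / north-east)
- the amount of product, in percent of the starting material charged of the flask you put first, at 5.0 min
- the amount of product, in percent of the starting material charged of the flask you put last, at 5.0 min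

Green's balance was 80.7% found against 80.0% dosed, and the asked time is the end of the dose, so I reckoned the correction instead of the product: what still stood. I read green's pseudo-first-order constant as product rate over mean [starting material] and scaled it by loading to south-west:

k(green) = 1.79 /min, k(south-west) = 1.88 /min

stock(south-west) = dose rate / k = 10.6%

With k held constant, the standing stock, the [starting material] at which consumption equals the dose, forms where 1/k is shorter than the dose, as in south-west. That gave me 89.4% product there, and a stock growing as loading falls put the flasks in order of loading. In north-east 1/k is longer than the dose, so I extended violet's last slope to the end of the dose and scaled by loading: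

product(north-east) = 19.9%

The forecast gave south-west > east > north > north-west > south-east > north-east, with 88% and 20%, and judged "Product killing looks weak".

The flasks gave south-west > east > north > north-west > south-east > north-east, with 88.6% in south-west and 17.0% in north-east.

starting material + enzyme → product + enzyme, rate k1*[starting material]*[enzyme]/(1 + ([starting material]/Km1) + ([starting material]/Ksi1)^2) (0.120 M, 37.0 mM, k = 480 /M/s); enzyme ⇌ dormant form (K = 0.200, k = 0.00710 /s); enzyme + product → spent catalyst (k = 0.0250 /M/s) In south-west, conversion kept pace with the dose while [starting material] stood at 9.56% at 2.50 min and 11.4% at 5.00 min, against my stock of 10.6%, and meanwhile enzyme went from 81.1% to 74.2% of the catalyst charged, dormant form from 16.3% to 15.1%, and spent catalyst from 2.56% to 10.7%. In east, the stock scaled by loading came to 21.3%, and 23.0% of [starting material] stood there at 5.00 min.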